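**Retrosynthetic overview**
- The C4–C4a and O1–C2 bonds of the 2H-pyran ring are cut together. This leads back to 2,4-dihydroxyacetophenone and an (E)-β-methyl enal that already carries the ferulate ester on its γ-CH2; no protecting groups are used.
- Enabling feature: O1 is a phenolic oxygen on a resorcinol-type benzene ring, and C4a is its ortho CH, para to the C7 hydroxyl. C2–C3=C4 is at the enal oxidation level with C2 fully substituted (CH3, CH2O-acyl). A vinyl ortho-quinone methide (O1=C8a–C4a=C4–C3=C2) can therefore form and close to the pyran ring.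
- One chiral Brønsted acid is asked to control the arene regiochemistry, both new bonds, the C3=C4 alkene and the C2 stereocentre.
- The enal comes from isoprene monoxide: TiCl4 SN2′ opening (sets the E alkene), Mitsunobu esterification with ferulic acid, N-oxide oxidation of the allylic chloride.
- Ring order: both benzene rings are purchased; the pyran ring is formed last.

Key step: step 4

Assumption: the C2 descriptor read from the target SMILES is (R). The sense of induction of the chiral acid cannot be predicted with certainty, so the (R)-catalyst written in step 4 stands for whichever antipode a first test shows to give (R)-9.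

**Step 1**
Reactants: 1 2-methyl-2-vinyloxirane (isoprene monoxide, racemic)
Product: 2 (E)-4-chloro-2-methylbut-2-en-1-ol
Conditions: TiCl4 (1.1 equiv), CH2Cl2, −85 °C; then H2O quench
Reagents that add atoms: titanium tetrachloride, Cl[Ti](Cl)(Cl)Cl
Why: Lewis-acid-mediated SN2′ (1,4-) opening of a vinyl epoxide, known for this epoxide, in which titanium-bound chloride is delivered to the vinyl terminus and the (E)-trisubstituted alkene should form selectively at low temperature.

**Step 2**
Reactants: 2 (E)-4-chloro-2-methylbut-2-en-1-ol; 3 (E)-ferulic acid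
Product: 4 (E)-4-chloro-2-methylbut-2-en-1-yl (E)-3-(4-hydroxy-3-methoxyphenyl)prop-2-enoate
Conditions: PPh3, DIAD, THF, 0 °C → rt
Reagents that add atoms: none
Why: Mitsunobu esterification, in which the carboxylic acid (far more acidic than the phenol) protonates the betaine and its carboxylate displaces the primary allylic alkoxyphosphonium by SN2, so the phenol should stay free and no stereocentre is involved.

**Step 3**
Reactants: 4 (E)-4-chloro-2-methylbut-2-en-1-yl (E)-ferulate
Product: 5 (E)-2-methyl-4-oxobut-2-en-1-yl (E)-3-(4-hydroxy-3-methoxyphenyl)prop-2-enoate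
Conditions: NMO (4 equiv), NaI (0.2 equiv), 4 Å MS, MeCN, 0 °C → rt
Reagents that add atoms: N-methylmorpholine N-oxide, C[N+]1([O-])CCOCC1
Why: Kornblum/Ganem-type N-oxide oxidation of an activated halide, in which iodide-assisted SN2 attack of the N-oxide oxygen on the allylic chloride gives an alkoxyammonium salt that eliminates to the enal under near-neutral conditions that should leave the ester, the phenol and the E geometry untouched.

**Step 4**
Reactants: 5 (E)-2-methyl-4-oxobut-2-en-1-yl (E)-ferulate; 6 2,4-dihydroxyacetophenone (1.2 equiv)
Product: 9 [(2R)-6-acetyl-7-hydroxy-2-methyl-2H-chromen-2-yl]methyl (E)-3-(4-hydroxy-3-methoxyphenyl)prop-2-enoate (target), via ortho-hydroxybenzylic carbinol 7 (not isolated), via vinyl ortho-quinone methide 8 (not isolated)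
Conditions: (R)-3,3′-bis(2,4,6-triisopropylphenyl)-H8-BINOL N-triflylphosphoramide (10 mol %), 5 Å MS, toluene/CH2Cl2, 0 °C → rt
Reagents that add atoms: none
Why: Proposed new method: the strong chiral acid, hydrogen-bonded to the free 4-OH of 6 and to the aldehyde of 5, should promote ortho Friedel–Crafts 1,2-addition of C5 of 6 to the enal to give carbinol 7 (either configuration), which loses water to the vinyl ortho-quinone methide 8, held as a hydrogen-bonded contact ion pair with the chiral phosphoramide anion, and 8 closes to the chromene. The closest known reaction types are the racemic amine- or boronic-acid-mediated condensation of phenols with β,β-disubstituted enals to 2H-chromenes, and the chiral N-triflylphosphoramide-catalysed enantioselective cyclisation of 2-(3-hydroxyalk-1-enyl)phenols to 2,2-disubstituted 2H-chromenes through the same kind of ion pair; what is new is reaching that ion pair directly from phenol plus enal with one catalyst. The pyran ring closes by oxa-6π electrocyclisation of the 1-oxatriene in 8 (thermal, disrotatory; equivalent to 6-endo attack of the phenol oxygen on the tertiary allyl-cation terminus). The C2 stereocentre is set under catalyst control, the chiral anion shielding one face of the CH3/CH2O-acyl-substituted terminus during C–O bond formation, and both epimers of 7 converge on the same planar intermediate. The step needs C5 over C3 regioselectivity on the arene and 1,2- over 1,4-addition to the enal. The first should be secured because the 2-OH is tied up in its hydrogen bond to the acetyl group and C3 lies crowded between two oxygen substituents, while acidic, non-phenoxide electrophilic substitution of 6 goes para to the 2-OH (after C5 attack only the 4-OH is ortho), and the second because the β,β-disubstituted enal terminus disfavours conjugate addition.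

**Compound list**
1 | 2-methyl-2-vinyloxirane (isoprene monoxide, racemic) | CC1(C=C)CO1 | starting material
2 | (E)-4-chloro-2-methylbut-2-en-1-ol | OC/C(C)=C/CCl | intermediate
3 | (E)-ferulic acid, (E)-3-(4-hydroxy-3-methoxyphenyl)prop-2-enoic acid | COc1cc(/C=C/C(=O)O)ccc1O | starting material
4 | (E)-4-chloro-2-methylbut-2-en-1-yl (E)-3-(4-hydroxy-3-methoxyphenyl)prop-2-enoate | COc1cc(/C=C/C(=O)OC/C(C)=C/CCl)ccc1O | intermediate
5 | (E)-2-methyl-4-oxobut-2-en-1-yl (E)-3-(4-hydroxy-3-methoxyphenyl)prop-2-enoate | COc1cc(/C=C/C(=O)OC/C(C)=C/C=O)ccc1O | intermediate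
6 | 2,4-dihydroxyacetophenone | CC(=O)c1ccc(O)cc1O | starting material
7 | (E)-4-(5-acetyl-2,4-dihydroxyphenyl)-4-hydroxy-2-methylbut-2-en-1-yl (E)-ferulate (carbinol, both configurations at the carbinol carbon) | COc1cc(/C=C/C(=O)OC/C(C)=C/C(O)c2cc(C(C)=O)c(O)cc2O)ccc1O | intermediate (not isolated)
8 | vinyl ortho-quinone methide: (E)-4-(3-acetyl-4-hydroxy-6-oxocyclohexa-2,4-dien-1-ylidene)-2-methylbut-2-en-1-yl (E)-ferulate | COc1cc(/C=C/C(=O)OC/C(C)=C/C=C2C=C(C(C)=O)C(O)=CC2=O)ccc1O | intermediate (not isolated)
9 | [(2R)-6-acetyl-7-hydroxy-2-methyl-2H-chromen-2-yl]methyl (E)-3-(4-hydroxy-3-methoxyphenyl)prop-2-enoate | COc1cc(/C=C/C(=O)OC[C@@]2(C)C=Cc3cc(C(C)=O)c(O)cc3O2)ccc1O | target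

**Step count and risks**
Total step count: 4. Longest linear sequence: 4 steps (1 → 2 → 4 → 5 → 9).

Steps most likely to fail:

1. Step 4 (proposed new method). Three processes may defeat it: attack of the enal at C3 of the arene (between the two oxygens) leading to the angular chromene; ring closure of catalyst-free ortho-quinone methide, which erodes the enantiomeric excess; and sluggish Friedel–Crafts addition of the acetyl-deactivated resorcinol. The fallback uses known chemistry, fixes the regiochemistry with a halogen and sets out from 6, 1 and 3, coming back to the route at 9. Compound 6 would be brominated para to the 2-OH (NBS, MeCN, 0 °C) to give 1-(5-bromo-2,4-dihydroxyphenyl)ethanone F1. In parallel, 3 would open epoxide 1 at its unsubstituted carbon (Cs2CO3 cat., DMF, 60 °C) to give racemic 2-hydroxy-2-methylbut-3-en-1-yl (E)-ferulate F2. Heck coupling of F1 with the vinyl group of F2 (Pd(OAc)2, P(o-tol)3, Et3N, MeCN, 80 °C, kept basic) should give racemic (E)-4-(5-acetyl-2,4-dihydroxyphenyl)-2-hydroxy-2-methylbut-3-en-1-yl (E)-ferulate F3. F3 would then be cyclised with the chiral N-triflylphosphoramide (toluene, −40 °C) in the known enantioselective, stereoconvergent allylic etherification, in which both enantiomers of F3 ionise to the same ion pair, to give 9.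

2. Step 3. The allylic chloride may be displaced by the free phenol of a second molecule, the N-oxide substitution may be slow, or the amine by-product may scramble the enal geometry, which would lower the enantioselectivity of step 4. The fallback sets out from 4 and comes back at 5, replacing halide-level oxidation by alcohol-level oxidation. Chloride 4 would be displaced with sodium formate (Bu4NI cat., DMF, rt) to give (E)-4-(formyloxy)-2-methylbut-2-en-1-yl (E)-ferulate F4. The formate alone would be cleaved (MeOH, NaHCO3, 0 °C) to give (E)-4-hydroxy-2-methylbut-2-en-1-yl (E)-ferulate F5. The allylic alcohol would then be oxidised with activated MnO2 (CH2Cl2, rt) to 5.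

3. Step 2. The phenol may be activated in competition with the acid, or the phosphine and carboxylate may attack the allylic chloride. The fallback sets out from 3 (with 2) and comes back at 4, switching from alcohol activation to acid activation with a protected phenol. Compound 3 would be bis-silylated (TBSCl, imidazole, DMF) to tert-butyldimethylsilyl (E)-3-[4-(tert-butyldimethylsilyloxy)-3-methoxyphenyl]prop-2-enoate F6. Its silyl ester alone would be hydrolysed (AcOH/THF/H2O, rt) to (E)-3-[4-(tert-butyldimethylsilyloxy)-3-methoxyphenyl]prop-2-enoic acid F7. Steglich esterification of F7 with 2 (EDC·HCl, DMAP cat., CH2Cl2, 0 °C) should give (E)-4-chloro-2-methylbut-2-en-1-yl (E)-3-[4-(tert-butyldimethylsilyloxy)-3-methoxyphenyl]prop-2-enoate F8. The aryl silyl ether would be removed with Et3N·3HF (THF, 0 °C) to give 4.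

**Further compounds**
F1 | step 4 | 1-(5-bromo-2,4-dihydroxyphenyl)ethanone | CC(=O)c1cc(Br)c(O)cc1O
F2 | step 4 | 2-hydroxy-2-methylbut-3-en-1-yl (E)-3-(4-hydroxy-3-methoxyphenyl)prop-2-enoate (racemic) | COc1cc(/C=C/C(=O)OCC(C)(O)C=C)ccc1O
F3 | step 4 | (E)-4-(5-acetyl-2,4-dihydroxyphenyl)-2-hydroxy-2-methylbut-3-en-1-yl (E)-3-(4-hydroxy-3-methoxyphenyl)prop-2-enoate (racemic) | COc1cc(/C=C/C(=O)OCC(C)(O)/C=C/c2cc(C(C)=O)c(O)cc2O)ccc1O
F4 | step 3 | (E)-4-(formyloxy)-2-methylbut-2-en-1-yl (E)-3-(4-hydroxy-3-methoxyphenyl)prop-2-enoate | COc1cc(/C=C/C(=O)OC/C(C)=C/COC=O)ccc1O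
F5 | step 3 | (E)-4-hydroxy-2-methylbut-2-en-1-yl (E)-3-(4-hydroxy-3-methoxyphenyl)prop-2-enoate | COc1cc(/C=C/C(=O)OC/C(C)=C/CO)ccc1O
F6 | step 2 | tert-butyldimethylsilyl (E)-3-[4-(tert-butyldimethylsilyloxy)-3-methoxyphenyl]prop-2-enoate | COc1cc(/C=C/C(=O)O[Si](C)(C)C(C)(C)C)ccc1O[Si](C)(C)C(C)(C)C
F7 | step 2 | (E)-3-[4-(tert-butyldimethylsilyloxy)-3-methoxyphenyl]prop-2-enoic acid | COc1cc(/C=C/C(=O)O)ccc1O[Si](C)(C)C(C)(C)C
F8 | step 2 | (E)-4-chloro-2-methylbut-2-en-1-yl (E)-3-[4-(tert-butyldimethylsilyloxy)-3-methoxyphenyl]prop-2-enoate | COc1cc(/C=C/C(=O)OC/C(C)=C/CCl)ccc1O[Si](C)(C)C(C)(C)C
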